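**Plan**

1. Retrosynthesis: the bond between the (E)-CH=CH unit and the allylic CH2 is cut first (Suzuki–Miyaura, alkenyl boronate + allylic bromide), then the CH=CH bond itself (Takai–Utimoto on an oxolane-2-carbaldehyde), then, in one operation, the lactone CH2–C(=O) bond, the lactone O–C(quaternary) bond and the oxolane O–C(quaternary) bond.
2. Enabling feature: the lactone ring oxygen on the quaternary lactone carbon and the oxolane ring oxygen on the adjacent oxolane CH are vicinal and anti, and so are the oxolane oxygen on the quaternary ring carbon and the exocyclic carbon beside it. Each pair is the retron of an (E)-trisubstituted epoxide opened with inversion at its tertiary carbon, and the ring CH2CH2 places the two epoxides 1,5 to each other.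
3. Therefore an acyclic 2,3:6,7-bis-epoxide carrying a phenylsulfonyl group on its terminal CH2 is carboxylated with CO2 and acidified in the same flask. The new carboxyl group closes the lactone on the 6,7-epoxide, and the hydroxyl it sets free closes the oxolane on the 2,3-epoxide.
4. Forward order: geranyl acetate → C-8 oxidation and bromide → methyl phenyl sulfone as CH2 linchpin → Sharpless and Shi epoxidations → carboxylative cascade (lactone, then oxolane) → SmI2 removal of the sulfone → glycol cleavage → alkenyl boronate. The butenolide arm is built separately from α-bromo-γ-butyrolactone and the halves are joined last.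
5. Stereochemistry: all three stereocentres come from the two reagent-controlled epoxidations (L-(+)-diethyl tartrate; D-fructose-derived Shi ketone), relayed by inversion at both quaternary carbons and retention at the oxolane CH. The trisubstituted (E)-alkenes come from geranyl acetate and from SeO2 oxidation of (E)-methyl groups, the disubstituted (E)-alkene from the Takai–Utimoto reaction.

Key step: step 6

Remark: the sulfonyl-bearing carbon of the key-step intermediates and product is formed as a mixture of epimers and is removed one step later; the sulfur-bearing lactones of the butenolide arm are racemic.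

**Route**

Step 1
Reactants: 1 geranyl acetate [(2E)-3,7-dimethylocta-2,6-dien-1-yl acetate]
Product: 2 (2E,6E)-8-hydroxy-3,7-dimethylocta-2,6-dien-1-yl acetate
Conditions: SeO2 (0.3 equiv), t-BuOOH, salicylic acid (cat.), CH2Cl2, 0 °C → rt
Reagents that add atoms: tert-butyl hydroperoxide CC(C)(C)OO (terminal oxidant); selenium dioxide O=[Se]=O (catalytic oxygen carrier)
Why: Sharpless–Umbreit allylic oxidation (ene reaction, then [2,3]-sigmatropic shift) should hydroxylate the (E)-methyl group of the electron-richer 6,7-alkene, which fixes the (E) geometry of the new allylic alcohol, while the 2,3-alkene is deactivated by the allylic acetate.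

Step 2
Reactants: 2 (2E,6E)-8-hydroxy-3,7-dimethylocta-2,6-dien-1-yl acetate
Product: 3 (2E,6E)-8-bromo-3,7-dimethylocta-2,6-dien-1-yl acetate
Conditions: CBr4, PPh3, CH2Cl2, 0 °C
Reagents that add atoms: carbon tetrabromide BrC(Br)(Br)Br
Why: Appel bromination of a primary allylic alcohol is an SN2 process that should proceed without allylic transposition or loss of alkene geometry and leaves the acetate alone.

Step 3
Reactants: 3 (2E,6E)-8-bromo-3,7-dimethylocta-2,6-dien-1-yl acetate; 4 methyl phenyl sulfone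
Product: 6 (2E,6E)-3,7-dimethyl-9-(phenylsulfonyl)nona-2,6-dien-1-ol, via sulfonyl acetate 5 (not isolated)
Conditions: 4 (2 equiv), n-BuLi, THF, −78 °C; add 3, −78 → 0 °C; then K2CO3 (cat.), MeOH, rt
Reagents that add atoms: none
Why: SN2 alkylation of lithiated methyl phenyl sulfone by the primary allylic bromide adds the last chain carbon together with a fully oxidised carbanion-stabilising group that should survive both epoxidations; in-situ transesterification then frees the allylic alcohol needed for step 4.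

Step 4
Reactants: 6 (2E,6E)-3,7-dimethyl-9-(phenylsulfonyl)nona-2,6-dien-1-ol
Product: 7 [(2S,3S)-3-methyl-3-[(3E)-4-methyl-6-(phenylsulfonyl)hex-3-en-1-yl]oxiran-2-yl]methanol
Conditions: Ti(OiPr)4 (10 mol %), L-(+)-diethyl tartrate (12 mol %), t-BuOOH, 4 Å MS, CH2Cl2, −20 °C
Reagents that add atoms: tert-butyl hydroperoxide CC(C)(C)OO
Why: Katsuki–Sharpless asymmetric epoxidation acts only on the allylic alcohol alkene and, with L-(+)-tartrate, should give the (2S,3S)-epoxy alcohol as it does with geraniol; these centres become the quaternary oxolane carbon (after inversion) and the carbinol that is cleaved in step 8.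

Step 5
Reactants: 7 [(2S,3S)-3-methyl-3-[(3E)-4-methyl-6-(phenylsulfonyl)hex-3-en-1-yl]oxiran-2-yl]methanol
Product: 8 [(2S,3S)-3-methyl-3-{2-[(2R,3R)-3-methyl-3-[2-(phenylsulfonyl)ethyl]oxiran-2-yl]ethyl}oxiran-2-yl]methanol
Conditions: D-fructose-derived Shi ketone (30 mol %), Oxone, K2CO3, Bu4NHSO4, MeCN–dimethoxymethane/aq. borate buffer (pH 10.5), 0 °C
Reagents that add atoms: potassium peroxymonosulfate (Oxone) [K+].OOS(=O)(=O)[O-]
Why: Shi epoxidation (chiral dioxirane, spiro transition state) of the remaining (E)-trisubstituted alkene should give the (R,R)-epoxide under reagent control, the sulfone and the epoxy alcohol being inert to Oxone; these centres become the oxolane CH (retention) and the lactone carbon (inversion).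

Step 6
Reactants: 8 [(2S,3S)-3-methyl-3-{2-[(2R,3R)-3-methyl-3-[2-(phenylsulfonyl)ethyl]oxiran-2-yl]ethyl}oxiran-2-yl]methanol
Product: 11 (5S)-5-[(2R,5R)-5-[(1S)-1,2-dihydroxyethyl]-5-methyloxolan-2-yl]-5-methyl-3-(phenylsulfonyl)oxolan-2-one, via epoxy acid 9 (not isolated), via hydroxy lactone 10 (not isolated)
Conditions: n-BuLi (2.1 equiv), THF, −78 °C, 20 min; CO2 (dry gas), −78 °C; then camphor-10-sulfonic acid (3 equiv) in CH2Cl2, −78 °C → rt
Reagents that add atoms: carbon dioxide O=C=O
Why: n-BuLi deprotonates the hydroxyl group and the α-sulfonyl CH2, and the sulfonyl carbanion is carboxylated by CO2 at −78 °C (classical CO2 capture by a sulfone-stabilised carbanion), which makes the C–C bond of the future lactone and gives 9 after protonation. Camphorsulfonic acid then starts an acid-catalysed epoxide-opening cascade of the kind used for oxolane polyethers: the carboxyl oxygen opens the 6,7-epoxide at its tertiary carbon (5-exo-tet, γ-lactone 10) and the secondary hydroxyl set free on the adjacent carbon opens the 2,3-epoxide at its tertiary carbon (5-exo-tet, oxolane). Both openings are SN2-like with inversion at the tertiary carbon, so the lactone carbon (S) and the quaternary oxolane carbon (R) arise from the (R)- and (S)-configured epoxide carbons, whereas the oxolane CH (R) and the side-chain carbinol (S) keep their epoxide C–O bonds. The step needs attack at the more substituted carbon of each epoxide and no 6-endo closure; the Markovnikov bias of the protonated trisubstituted epoxides, the 5-exo geometry and, for the 2,3-epoxide, the electron-withdrawing hydroxymethyl group should secure this, and an epoxonium pathway (second epoxide activated first) leads to the same product. The carbanion must meet CO2 before it attacks the γ,δ-epoxide, which the low temperature and the hindered tertiary near carbon of that epoxide should ensure; the sulfonyl-bearing carbon forms as an epimer mixture and is erased in step 7.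

Step 7
Reactants: 11 (5S)-5-[(2R,5R)-5-[(1S)-1,2-dihydroxyethyl]-5-methyloxolan-2-yl]-5-methyl-3-(phenylsulfonyl)oxolan-2-one
Product: 12 (5S)-5-[(2R,5R)-5-[(1S)-1,2-dihydroxyethyl]-5-methyloxolan-2-yl]-5-methyloxolan-2-one
Conditions: SmI2 (3 equiv), THF–MeOH, −78 °C
Reagents that add atoms: none
Why: SmI2 reduces α-sulfonyl lactones by single-electron transfer with C–S cleavage to a samarium enolate that methanol protonates, which should remove the helper group and its stereocentre without touching the diol or the lactone.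

Step 8
Reactants: 12 (5S)-5-[(2R,5R)-5-[(1S)-1,2-dihydroxyethyl]-5-methyloxolan-2-yl]-5-methyloxolan-2-one
Product: 13 (2R,5R)-2-methyl-5-[(2S)-2-methyl-5-oxooxolan-2-yl]oxolane-2-carbaldehyde
Conditions: NaIO4, THF–pH 7 buffer, 0 °C → rt
Reagents that add atoms: none
Why: Malaprade glycol cleavage should give the aldehyde under neutral conditions; its α-carbon is quaternary and cannot epimerise.

Step 9
Reactants: 13 (2R,5R)-2-methyl-5-[(2S)-2-methyl-5-oxooxolan-2-yl]oxolane-2-carbaldehyde
Product: 14 (5S)-5-methyl-5-[(2R,5R)-5-methyl-5-[(E)-2-(4,4,5,5-tetramethyl-1,3,2-dioxaborolan-2-yl)ethenyl]oxolan-2-yl]oxolan-2-one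
Conditions: CrCl2 (8 equiv), Cl2CHBpin (2 equiv), LiI (4 equiv), THF, rt
Reagents that add atoms: 2-(dichloromethyl)-4,4,5,5-tetramethyl-1,3,2-dioxaborolane ClC(Cl)B1OC(C)(C)C(C)(C)O1
Why: Takai–Utimoto olefination (boron variant): the gem-dichromium reagent adds to the aldehyde and anti-elimination from the preferred β-oxido chromium intermediate should give the (E)-alkenyl boronate, the lactone being inert to Cr(II).

Step 10
Reactants: 15 3-bromooxolan-2-one (α-bromo-γ-butyrolactone)
Product: 16 3-(phenylsulfanyl)oxolan-2-one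
Conditions: PhSH, Et3N, CH2Cl2, 0 °C → rt
Reagents that add atoms: thiophenol Sc1ccccc1
Why: SN2 displacement of the α-bromide by thiophenolate should give the α-phenylsulfanyl lactone, a latent butenolide.

Step 11
Reactants: 16 3-(phenylsulfanyl)oxolan-2-one; 17 5-bromo-2-methylpent-2-ene
Product: 18 3-(4-methylpent-3-en-1-yl)-3-(phenylsulfanyl)oxolan-2-one
Conditions: NaH, DMF, 0 °C; 17, Bu4NI (cat.), rt
Reagents that add atoms: none
Why: alkylation of the sulfur-stabilised lactone enolate with the primary homoallylic bromide (iodide catalysis) should form the quaternary α-carbon, as in the standard acetogenin butenolide sequence.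

Step 12
Reactants: 18 3-(4-methylpent-3-en-1-yl)-3-(phenylsulfanyl)oxolan-2-one
Product: 20 3-(4-methylpent-3-en-1-yl)furan-2(5H)-one, via sulfoxide 19 (not isolated)
Conditions: mCPBA (1.0 equiv), CH2Cl2, −78 °C; then toluene, CaCO3, 110 °C
Reagents that add atoms: none
Why: S-oxidation at −78 °C is much faster than epoxidation of the trisubstituted alkene, and thermal syn-elimination (Ei) of the sulfoxide toward the ring CH2 should give the endocyclic α-substituted butenolide.

Step 13
Reactants: 20 3-(4-methylpent-3-en-1-yl)furan-2(5H)-one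
Product: 21 3-[(3E)-5-hydroxy-4-methylpent-3-en-1-yl]furan-2(5H)-one
Conditions: SeO2 (0.3 equiv), t-BuOOH, CH2Cl2, rt
Reagents that add atoms: tert-butyl hydroperoxide CC(C)(C)OO (terminal oxidant); selenium dioxide O=[Se]=O (catalytic oxygen carrier)
Why: SeO2/t-BuOOH allylic oxidation should take place at the (E)-methyl group of the electron-rich trisubstituted alkene and not at the electron-poor butenolide, giving the (E)-allylic alcohol.

Step 14
Reactants: 21 3-[(3E)-5-hydroxy-4-methylpent-3-en-1-yl]furan-2(5H)-one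
Product: 22 3-[(3E)-5-bromo-4-methylpent-3-en-1-yl]furan-2(5H)-one
Conditions: CBr4, PPh3, CH2Cl2, 0 °C
Reagents that add atoms: carbon tetrabromide BrC(Br)(Br)Br
Why: Appel bromination (SN2) should keep the (E) geometry and leave the butenolide untouched.

Step 15
Reactants: 14 (5S)-5-methyl-5-[(2R,5R)-5-methyl-5-[(E)-2-(4,4,5,5-tetramethyl-1,3,2-dioxaborolan-2-yl)ethenyl]oxolan-2-yl]oxolan-2-one; 22 3-[(3E)-5-bromo-4-methylpent-3-en-1-yl]furan-2(5H)-one
Product: 23 (5S)-5-methyl-5-[(2R,5R)-5-methyl-5-[(1E,4E)-4-methyl-7-(2-oxo-2,5-dihydrofuran-3-yl)hepta-1,4-dien-1-yl]oxolan-2-yl]oxolan-2-one (target)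
Conditions: Pd(PPh3)4 (5 mol %), CsF (3 equiv), THF, 50 °C
Reagents that add atoms: none
Why: Suzuki–Miyaura coupling of the (E)-alkenyl boronate with the allylic bromide: the π-allylpalladium intermediate should be attacked at its unsubstituted CH2 terminus with retention of both alkene geometries, under fluoride activation mild enough for the butenolide and the γ-lactone.

**Compound list**

1 | geranyl acetate, (2E)-3,7-dimethylocta-2,6-dien-1-yl acetate | CC(C)=CCC/C(C)=C/COC(C)=O | starting material
2 | (2E,6E)-8-hydroxy-3,7-dimethylocta-2,6-dien-1-yl acetate | OC/C(C)=C/CC/C(C)=C/COC(C)=O | intermediate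
3 | (2E,6E)-8-bromo-3,7-dimethylocta-2,6-dien-1-yl acetate | BrC/C(C)=C/CC/C(C)=C/COC(C)=O | intermediate
4 | methyl phenyl sulfone | CS(=O)(=O)c1ccccc1 | starting material
5 | (2E,6E)-3,7-dimethyl-9-(phenylsulfonyl)nona-2,6-dien-1-yl acetate | O=S(=O)(CC/C(C)=C/CC/C(C)=C/COC(C)=O)c1ccccc1 | intermediate
6 | (2E,6E)-3,7-dimethyl-9-(phenylsulfonyl)nona-2,6-dien-1-ol | O=S(=O)(CC/C(C)=C/CC/C(C)=C/CO)c1ccccc1 | intermediate
7 | [(2S,3S)-3-methyl-3-[(3E)-4-methyl-6-(phenylsulfonyl)hex-3-en-1-yl]oxiran-2-yl]methanol | OC[C@@H]1O[C@@]1(C)CC/C=C(\C)CCS(=O)(=O)c1ccccc1 | intermediate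
8 | [(2S,3S)-3-methyl-3-{2-[(2R,3R)-3-methyl-3-[2-(phenylsulfonyl)ethyl]oxiran-2-yl]ethyl}oxiran-2-yl]methanol | OC[C@@H]1O[C@@]1(C)CC[C@H]1O[C@]1(C)CCS(=O)(=O)c1ccccc1 | intermediate
9 | 3-[(2R,3R)-3-{2-[(2S,3S)-3-(hydroxymethyl)-2-methyloxiran-2-yl]ethyl}-2-methyloxiran-2-yl]-2-(phenylsulfonyl)propanoic acid (epimers at C-2) | OC[C@@H]1O[C@@]1(C)CC[C@H]1O[C@]1(C)CC(C(=O)O)S(=O)(=O)c1ccccc1 | intermediate
10 | (5S)-5-[(1R)-1-hydroxy-3-[(2S,3S)-3-(hydroxymethyl)-2-methyloxiran-2-yl]propyl]-5-methyl-3-(phenylsulfonyl)oxolan-2-one (epimers at C-3) | OC[C@@H]1O[C@@]1(C)CC[C@@H](O)[C@]2(C)CC(S(=O)(=O)c3ccccc3)C(=O)O2 | intermediate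
11 | (5S)-5-[(2R,5R)-5-[(1S)-1,2-dihydroxyethyl]-5-methyloxolan-2-yl]-5-methyl-3-(phenylsulfonyl)oxolan-2-one (epimers at C-3) | OC[C@H](O)[C@@]1(C)CC[C@H]([C@]2(C)CC(S(=O)(=O)c3ccccc3)C(=O)O2)O1 | intermediate
12 | (5S)-5-[(2R,5R)-5-[(1S)-1,2-dihydroxyethyl]-5-methyloxolan-2-yl]-5-methyloxolan-2-one | OC[C@H](O)[C@@]1(C)CC[C@H]([C@]2(C)CCC(=O)O2)O1 | intermediate
13 | (2R,5R)-2-methyl-5-[(2S)-2-methyl-5-oxooxolan-2-yl]oxolane-2-carbaldehyde | O=C[C@@]1(C)CC[C@H]([C@]2(C)CCC(=O)O2)O1 | intermediate
14 | (5S)-5-methyl-5-[(2R,5R)-5-methyl-5-[(E)-2-(4,4,5,5-tetramethyl-1,3,2-dioxaborolan-2-yl)ethenyl]oxolan-2-yl]oxolan-2-one | CC1(C)OB(/C=C/[C@@]2(C)CC[C@H]([C@]3(C)CCC(=O)O3)O2)OC1(C)C | intermediate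
15 | 3-bromooxolan-2-one (α-bromo-γ-butyrolactone, racemic) | BrC1CCOC1=O | starting material
16 | 3-(phenylsulfanyl)oxolan-2-one (racemic) | O=C1OCCC1Sc1ccccc1 | intermediate
17 | 5-bromo-2-methylpent-2-ene | CC(C)=CCCBr | starting material
18 | 3-(4-methylpent-3-en-1-yl)-3-(phenylsulfanyl)oxolan-2-one (racemic) | CC(C)=CCCC1(Sc2ccccc2)CCOC1=O | intermediate
19 | 3-(4-methylpent-3-en-1-yl)-3-(phenylsulfinyl)oxolan-2-one (stereoisomer mixture) | CC(C)=CCCC1(S(=O)c2ccccc2)CCOC1=O | intermediate
20 | 3-(4-methylpent-3-en-1-yl)furan-2(5H)-one | CC(C)=CCCC1=CCOC1=O | intermediate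
21 | 3-[(3E)-5-hydroxy-4-methylpent-3-en-1-yl]furan-2(5H)-one | OC/C(C)=C/CCC1=CCOC1=O | intermediate
22 | 3-[(3E)-5-bromo-4-methylpent-3-en-1-yl]furan-2(5H)-one | BrC/C(C)=C/CCC1=CCOC1=O | intermediate
23 | (5S)-5-methyl-5-[(2R,5R)-5-methyl-5-[(1E,4E)-4-methyl-7-(2-oxo-2,5-dihydrofuran-3-yl)hepta-1,4-dien-1-yl]oxolan-2-yl]oxolan-2-one | C/C(=C\CCC1=CCOC1=O)C/C=C/[C@@]1(C)CC[C@H]([C@]2(C)CCC(=O)O2)O1 | target

**Step count and risks**

Total step count: 15. Longest linear sequence: 10 steps (steps 1–9 and 15).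

Steps most likely to fail:

Step 6. The sulfonyl carbanion may alkylate itself on the nearby epoxide (three- or four-membered carbocycle) before CO2 reaches it. In the acid stage, regiocontrol may be lost (6-endo closure) or an external nucleophile may intercept a protonated epoxide. Fallback, from 3 back to 11: the carboxyl carbon is brought in with the linchpin and the cascade is ended by an ester. Bromide 3 alkylates tert-butyl (phenylsulfonyl)acetate (NaH, DMF) to give tert-butyl (4E,8E)-10-acetoxy-4,8-dimethyl-2-(phenylsulfonyl)deca-4,8-dienoate F1. Methanolysis (K2CO3, MeOH) gives tert-butyl (4E,8E)-10-hydroxy-4,8-dimethyl-2-(phenylsulfonyl)deca-4,8-dienoate F2. Epoxidation as in steps 4 and 5 gives tert-butyl (4E)-7-[(2S,3S)-3-(hydroxymethyl)-2-methyloxiran-2-yl]-4-methyl-2-(phenylsulfonyl)hept-4-enoate F3 and then tert-butyl 3-[(2R,3R)-3-{2-[(2S,3S)-3-(hydroxymethyl)-2-methyloxiran-2-yl]ethyl}-2-methyloxiran-2-yl]-2-(phenylsulfonyl)propanoate F4. With BF3·OEt2 or camphorsulfonic acid in CH2Cl2, the ester carbonyl oxygen of F4 should open the 6,7-epoxide with loss of isobutene and the freed hydroxyl should close the oxolane, which gives 11.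

Step 15. The fluoride or adventitious base may open or isomerise the butenolide, the π-allyl intermediate may couple at its substituted terminus or lose the (E) geometry, and the boronate may protodeboronate. Fallback, from 13 back to 23: a base-free Stille union replaces steps 9 and 15. Aldehyde 13 is homologated with the Ohira–Bestmann reagent (K2CO3, MeOH) to (5S)-5-[(2R,5R)-5-ethynyl-5-methyloxolan-2-yl]-5-methyloxolan-2-one F5. Pd-catalysed hydrostannylation (Bu3SnH, PdCl2(PPh3)2) gives (5S)-5-methyl-5-[(2R,5R)-5-methyl-5-[(E)-2-(tributylstannyl)ethenyl]oxolan-2-yl]oxolan-2-one F6. Coupling of F6 with bromide 22 (Pd2(dba)3, AsPh3, NMP) gives 23.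

Step 12. The sulfoxide may eliminate toward the side-chain CH2 (exocyclic alkylidene lactone) and the peracid may attack the trisubstituted alkene. Fallback, from 17 back to 20: the butenolide is built by Z-selective olefination and lactonisation. Bromide 17 alkylates ethyl 2-(diphenoxyphosphoryl)acetate (NaH, DMSO) to give ethyl 2-(diphenoxyphosphoryl)-6-methylhept-5-enoate F7. An Ando-type Horner–Wadsworth–Emmons reaction with (tert-butyldimethylsilyloxy)acetaldehyde (NaH, THF, −78 °C) gives ethyl (2Z)-2-{2-[(tert-butyldimethylsilyl)oxy]ethylidene}-6-methylhept-5-enoate F8. TsOH in MeOH removes the silyl group and the (Z)-γ-hydroxy ester should close to butenolide 20.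

Further compounds
F1 | step 6 | tert-butyl (4E,8E)-10-acetoxy-4,8-dimethyl-2-(phenylsulfonyl)deca-4,8-dienoate | O=S(=O)(C(C/C(C)=C/CC/C(C)=C/COC(C)=O)C(=O)OC(C)(C)C)c1ccccc1
F2 | step 6 | tert-butyl (4E,8E)-10-hydroxy-4,8-dimethyl-2-(phenylsulfonyl)deca-4,8-dienoate | O=S(=O)(C(C/C(C)=C/CC/C(C)=C/CO)C(=O)OC(C)(C)C)c1ccccc1
F3 | step 6 | tert-butyl (4E)-7-[(2S,3S)-3-(hydroxymethyl)-2-methyloxiran-2-yl]-4-methyl-2-(phenylsulfonyl)hept-4-enoate | OC[C@@H]1O[C@@]1(C)CC/C=C(\C)CC(C(=O)OC(C)(C)C)S(=O)(=O)c1ccccc1
F4 | step 6 | tert-butyl 3-[(2R,3R)-3-{2-[(2S,3S)-3-(hydroxymethyl)-2-methyloxiran-2-yl]ethyl}-2-methyloxiran-2-yl]-2-(phenylsulfonyl)propanoate | OC[C@@H]1O[C@@]1(C)CC[C@H]1O[C@]1(C)CC(C(=O)OC(C)(C)C)S(=O)(=O)c1ccccc1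
F5 | step 15 | (5S)-5-[(2R,5R)-5-ethynyl-5-methyloxolan-2-yl]-5-methyloxolan-2-one | C#C[C@@]1(C)CC[C@H]([C@]2(C)CCC(=O)O2)O1
F6 | step 15 | (5S)-5-methyl-5-[(2R,5R)-5-methyl-5-[(E)-2-(tributylstannyl)ethenyl]oxolan-2-yl]oxolan-2-one | CCCC[Sn](CCCC)(CCCC)/C=C/[C@@]1(C)CC[C@H]([C@]2(C)CCC(=O)O2)O1
F7 | step 12 | ethyl 2-(diphenoxyphosphoryl)-6-methylhept-5-enoate | CCOC(=O)C(CCC=C(C)C)P(=O)(Oc1ccccc1)Oc1ccccc1
F8 | step 12 | ethyl (2Z)-2-{2-[(tert-butyldimethylsilyl)oxy]ethylidene}-6-methylhept-5-enoate | CCOC(=O)/C(CCC=C(C)C)=C\CO[Si](C)(C)C(C)(C)C
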